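(All runs come from a simulation with made-up constants.)

If a rate falls faster than its starting material does, try the square of that level. Here red has its starting material fed over 3.0 h, violet has its reagent fed over the same time, and teal is charged together at the start.

| flask | starting material | reagent | remark | time |
|---|---|---|---|---|
| Tuesday's | 0.10 M | 0.18 M | run made earlier |  |
| Friday's | 0.10 M | 0.12 M | run made earlier |  |
| Saturday's | 0.10 M | 0.27 M | run made earlier |  |
| red | 0.10 M (fed, over 3.0 h) | 0.180 M | all else is in the flask from the start; the feed brings no volume worth counting | 8.0 h |
| violet | 0.10 M | 0.180 M (fed, over 3.0 h) | all else is in the flask from the start; the feed brings no volume worth counting | 8.0 h |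
| teal | 0.10 M | 0.180 M | everything together at the start | 8.0 h |

- Tuesday's (time / h: product / %, starting material / %): 0.667: 7, 91; 2.00: 20, 77; 4.00: 36, 65; 6.00: 48, 54; 8.00: 53, 49
- Friday's (time / h: product / %, starting material / %): 0.500: 5, 95; 1.00: 11, 88; 2.00: 18, 84; 3.00: 24, 76; 6.00: 42, 63
- Saturday's (time / h: product / %, starting material / %): 0.500: 10, 91; 1.00: 16, 82; 2.00: 25, 75; 3.00: 36, 63; 6.00: 53, 52

(each reading ± 1.5 percentage points)

- the flask that comes out highest in amount of product, in percent of the starting material charged, or "all alike" when all lie within 1.5 percentage points (red / violet / teal / all alike)
- product at the end, in percent of the starting material charged, red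
- product at the end, in percent of the starting material charged, violet
- product at the end, in percent of the starting material charged, teal

Tuesday's run has teal's charges, and its numbers seem not to fit. From 4.00 h to 8.00 h the mean rate stands at 0.425 of the rate over the first 2.00 h, yet the mean starting material stands at 0.644 of its early value, a gap too wide for scatter. Square that level and you get 0.415.

So let a be the starting material left, as a fraction of the charge, and read the run as second order in a: the reciprocal of a then climbs steadily. Call that hourly climb the clock g (a pseudo-second-order constant). With the mean conversion at the last reading taken from both columns: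

g = 52.0 % / (1 − 52.0 %) / 8.00 h = 0.135 h⁻¹

Teal, by my reckoning, gives 52.0 %. For red, the mean square of a level rising steadily from zero is a third of the top's square, so iterate, holding reagent as in Tuesday's run:

first round: a = 1 − g·3.0 h/3 = 86.5 %

second round, scaling that loss by the square of a: a = 89.9 %

then the clock runs on to 8.0 h: product = 44.1 %

The forecast reads the sag otherwise, “The loss looks like reagent destroying itself”. It gives red 45 %, violet 49 %, teal 52.5 %, and names teal.

Teal gives 51.1 %, violet 47.8 % and red 44.3 %, so teal stands highest.

    starting material + reagent → product, rate k1*[starting material]^2*[reagent]^0.5 (k = 3.40 M⁻¹·⁵ h⁻¹)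

Red held 87.9 % starting material at 3.00 h, against the second round's 89.9 %. Read as second order in a, the clock scales with the charge, so for red with 0.060 M starting material, g = 0.0813 h⁻¹. The same two rounds give a = 93.1 % and product 32.4 %. That flask gave 33.4 %.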